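Slowness in a flask like this means that a Ux molecule waits long for a living end, so I follow one molecule and ask how long it waits.

| setting | red | green | grey |
|---|---|---|---|
| Ux | 0.10 M | 0.10 M | 0.10 M |
| Dx | 2.00 mM | 2.00 mM | 2.00 mM |
| Gy | 0.50 mM | 0.50 mM | 0.50 mM |
| temperature | 20 °C | 0 °C |  |
| time | 80 s | 80 s | 80 s |
| remark |  |  | at 0 °C until 25 s, from then on at 20 °C |

    Ux + Gy → Dz + Qi (k1 = 8.2 L mol⁻¹ s⁻¹, Ea1 = 37.0 kJ mol⁻¹)
    Ux + Dz → Qi + Dz, rate k2*[Dz]*[Ux] (k2 = 20 L mol⁻¹ s⁻¹, Ea2 = 51.0 kJ mol⁻¹)
    Ux + Gy → UxGy (k3 = 0.030 L mol⁻¹ s⁻¹, Ea3 = 43.0 kJ mol⁻¹)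
    Dx + Ux → DxUx (k4 = 1.3 L mol⁻¹ s⁻¹, Ea4 = 57.0 kJ mol⁻¹)
    Jo ⇌ Qi, rate k5*(cs5 - [Qi]) while solid is left; crystals form when [Qi] > cs5 (cs5 = 1.2 mM, k5 = 1.1 s⁻¹)
    (constants at 20 °C)

- for Qi the Jo is counted in
- as a solid, counted per litre of solution: Jo
- at 20 °C the constants are as listed, elsewhere as the activation energies make them

1. which flask leads in amount of Qi, in percent of the Ux charged ("all alike" within 1.5 percentage points) (red / green / grey / all alike)
2. how much Qi is there at the end, in percent of the Ux charged: red
3. how much Qi is there at the end, in percent of the Ux charged: green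
4. how much Qi is there at the end, in percent of the Ux charged: grey

The first fork belongs to Gy. At 20 °C, meeting Ux, it becomes a living end Dz 273 times as often as it becomes UxGy. With that selectivity factor I count the charge of 0.50 mM as living ends. Even cold, Gy lasts about 3.71 s, far shorter than the 80 s of the run.

Growth gives the living end back, so Ux falls in a pseudo-first-order way. At 20 °C a Ux molecule waits 100 s. This waiting time, one over the growth constant times the living ends, is what I carry. Between the flasks the first step speeds up 3.0 times. The logarithm of such a factor goes with the activation energy, so growth speeds up 4.63 times, and at 0 °C the wait is 463 s.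

Time divided by the wait, added up stretch by stretch, gives a count. The fraction of Ux not yet grown is e to the minus count. The second fork is Dx, which can bind 2.00 % of the Ux charged. At 20 °C it needs about 7.69 s for this, less than the warm time of red or of grey, so I reduce the grown fraction by that full share in those two flasks. At 0 °C it needs about 42.6 s, which is of the same order as the run, so in green I reckon a smaller share of 1.69 %. Jo is counted with Qi, so I reckon no crystals.

Red has a count of 0.800, green 0.173 and grey 0.604. That gives me 54.0 %, 15.6 % and 44.4 %.

Beside grey stands a neighbour that looks nearly the same: the same temperatures, the same Dx, but 1.3 × 10⁻⁴ M of Gy. Its waits stretch 3.85 times, so its count is 0.157, less than grey's. I expect 14.2 % there. Both lose the same share to Dx, so the gap lies in the count.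

The forecast names red as leader, with 53.4 % in red, 15 % in green and 44 % in grey, and says “the result rests on the temperature dependence”. My red stands slightly above its figure.

The flasks give 53.6 % in red, 15.4 % in green and 44.3 % in grey, so red leads. In grey, Gy is down to 0.140 % of its charge at 25.0 s, and Dx is down to 10.4 % of its charge at 40.0 s. Growth runs on throughout, with living ends at 4.98 × 10⁻⁴ M at 80.0 s, and 40 % of its turnover is done by 40.0 s. The neighbour ends at 14.2 %. Grey read at 2.5 min has a count of 1.30, which gives 71.3 %, and the reading there is 71.3 %.

(The numbers stand for no real mixture; the result is computed.)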